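The synthesis rests on the single CH2 carbon that links C3 of the benzofuran to C1 of resorcinol ring C. It sits between two sp2 carbons, so it can enter as carbon monoxide and be deoxygenated later. In one palladium-catalysed operation an ortho-alkynylphenol, CO and an aryl iodide are merged. This forms O1–C2, C3–C(=O) and C(=O)–C1(ring C) and closes the furan ring. One precursor is a diarylacetylene carrying ring A and one free phenol, with all other oxygens as MOM ethers. The other is the complete MOM-protected 3-arylcoumarin, iodinated on ring C. Both 1,1-dimethylallyl groups come from one aldehyde. Reduction, ionic deoxygenation and global MOM removal finish the synthesis.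

Key step: step 12

Assumption: ring A is the 2,4-dioxygenated phenyl on benzofuran C2 and ring C is the resorcinol ring between the CH2 and coumarin C3; methyl 2,4-dihydroxyphenylacetate is taken as a catalogue compound (otherwise one Fischer esterification of the acid); the target has no stereocentre, so no stereocontrol is needed.

Step 1
Reactants: 1 5-bromo-2,4-dihydroxybenzaldehyde
Product: 2 5-bromo-2,4-bis(methoxymethoxy)benzaldehyde
Conditions: MOMCl (3 equiv), i-Pr2NEt (4 equiv), CH2Cl2, 0 °C → reflux
Reagents that add atoms: chloromethyl methyl ether (MOMCl), COCCl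
Why: Base-mediated O-alkylation (MOM ether formation) of both phenols, in which excess reagent and gentle heating overcome the hydrogen bond between the 2-OH and the aldehyde while bromide and aldehyde stay untouched.

Step 2
Reactants: 2 5-bromo-2,4-bis(methoxymethoxy)benzaldehyde
Product: 3 1-bromo-5-(dimethoxymethyl)-2,4-bis(methoxymethoxy)benzene
Conditions: HC(OMe)3, PPTS (cat.), MeOH, rt; Et3N quench
Reagents that add atoms: trimethyl orthoformate, COC(OC)OC; methanol, CO
Why: Acid-catalysed acetalisation driven by orthoformate as water scavenger, needed because an allylboronate would otherwise add to the free aldehyde (allylboration) in step 3, and run with PPTS at room temperature, which is too weak to cleave aryl MOM ethers.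

Step 3
Reactants: 3 1-bromo-5-(dimethoxymethyl)-2,4-bis(methoxymethoxy)benzene; 4 prenylboronic acid pinacol ester
Product: 6 2,4-bis(methoxymethoxy)-5-(2-methylbut-3-en-2-yl)benzaldehyde, via reverse-prenylated dimethyl acetal 5 (not isolated)
Conditions: 4 (1.5 equiv), Pd(OAc)2 (3 mol %), bulky dialkylbiarylphosphine of the γ-selective type (6 mol %, fixed by a short screen), K3PO4 (aq), MeCN, 70 °C; then 10 % aq citric acid, THF, rt
Reagents that add atoms: prenylboronic acid pinacol ester 4, CC(C)=CCB1OC(C)(C)C(C)(C)O1; water, O
Why: γ-Selective Suzuki–Miyaura allyl–aryl coupling, a known ligand-controlled reaction of 3,3-disubstituted allylboronates in which SE2'-type transmetalation puts palladium on the tertiary allyl carbon and fast reductive elimination fixes the aryl–C(CH3)2 bond before σ–π–σ isomerisation, followed by hydrolysis of the very electron-rich acetal with an acid too weak for the MOM ethers.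

Step 4
Reactants: 6 2,4-bis(methoxymethoxy)-5-(2-methylbut-3-en-2-yl)benzaldehyde
Product: 7 1-ethynyl-2,4-bis(methoxymethoxy)-5-(2-methylbut-3-en-2-yl)benzene (ring A acetylene)
Conditions: dimethyl (1-diazo-2-oxopropyl)phosphonate (1.3 equiv), K2CO3 (2 equiv), MeOH, rt
Reagents that add atoms: dimethyl (1-diazo-2-oxopropyl)phosphonate, COP(=O)(OC)C(=[N+]=[N-])C(C)=O
Why: Ohira–Bestmann variant of the Seyferth–Gilbert homologation, in which methanolysis frees the diazomethylphosphonate anion and its Horner–Wadsworth–Emmons-type addition, loss of N2 and 1,2-hydride shift give the terminal alkyne under a mild base that MOM ethers and the vinyl group tolerate.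

Step 5
Reactants: 6 2,4-bis(methoxymethoxy)-5-(2-methylbut-3-en-2-yl)benzaldehyde
Product: 8 2-hydroxy-4-(methoxymethoxy)-5-(2-methylbut-3-en-2-yl)benzaldehyde
Conditions: MgBr2·OEt2 (2 equiv), CH2Cl2/Et2O, 0 °C → rt; then H2O
Reagents that add atoms: none
Why: Chelation-directed ether cleavage, the principle behind the known selective dealkylation of alkoxy groups ortho to an aryl carbonyl: magnesium binds the aldehyde oxygen and the ortho ether oxygen in a six-membered chelate, so only that MOM group is activated for bromide attack while the para MOM ether and the alkene remain.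

Step 6
Reactants: 9 4-iodoresorcinol
Product: 10 2-iodo-5-(methoxymethoxy)phenol
Conditions: NaH (2.2 equiv), DMF, 0 °C; MOMCl (1.0 equiv), −20 → 0 °C; then 1 M HCl to pH 6, 0 °C
Reagents that add atoms: chloromethyl methyl ether (MOMCl), COCCl
Why: Site-selective mono-O-alkylation of a bis-phenoxide: with both oxygens ionised the choice depends on nucleophilicity alone, and the oxygen para to iodine is both the more basic and the unhindered one, so one equivalent of MOMCl should go there, in line with the known remote mono-etherification of 4-haloresorcinols.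

Step 7
Reactants: 10 2-iodo-5-(methoxymethoxy)phenol; 7 ring A acetylene
Product: 11 2-{[2,4-bis(methoxymethoxy)-5-(2-methylbut-3-en-2-yl)phenyl]ethynyl}-5-(methoxymethoxy)phenol
Conditions: PdCl2(PPh3)2 (3 mol %), CuI (5 mol %), Et3N/THF, rt, degassed
Reagents that add atoms: none
Why: Sonogashira coupling of an aryl iodide at room temperature, where free ortho-iodophenols are known to give isolable ortho-alkynylphenols because cycloisomerisation to the benzofuran needs heat or a stronger base.

Step 8
Reactants: 12 methyl 2,4-dihydroxyphenylacetate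
Product: 13 methyl 2-[2,4-bis(methoxymethoxy)phenyl]acetate
Conditions: MOMCl (3 equiv), i-Pr2NEt (4 equiv), CH2Cl2, 0 °C → rt
Reagents that add atoms: chloromethyl methyl ether (MOMCl), COCCl
Why: MOM ether formation on both phenols under an amine base, mild enough that the methyl ester stays open-chain and does not lactonise onto the ortho oxygen.

Step 9
Reactants: 13 methyl 2-[2,4-bis(methoxymethoxy)phenyl]acetate
Product: 14 methyl 2-[5-iodo-2,4-bis(methoxymethoxy)phenyl]acetate
Conditions: NIS (1.05 equiv), MeCN, 0 °C → rt, dark
Reagents that add atoms: N-iodosuccinimide, O=C1CCC(=O)N1I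
Why: Electrophilic aromatic iodination: C5 is para to the 2-OMOM and ortho to the 4-OMOM group and is the only doubly activated position not wedged between two substituents, so iodine should enter there and not at C3.

Step 10
Reactants: 14 methyl 2-[5-iodo-2,4-bis(methoxymethoxy)phenyl]acetate
Product: 15 2-[5-iodo-2,4-bis(methoxymethoxy)phenyl]acetic acid
Conditions: LiOH (3 equiv), THF/MeOH/H2O, rt; then 1 M HCl to pH 4, 0 °C
Reagents that add atoms: lithium hydroxide, [Li+].[OH-]
Why: Ester saponification, to which aryl iodide and MOM ethers are inert, with a cold and only mildly acidic work-up that keeps the acetals intact.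

Step 11
Reactants: 15 2-[5-iodo-2,4-bis(methoxymethoxy)phenyl]acetic acid; 8 2-hydroxy-4-(methoxymethoxy)-5-(2-methylbut-3-en-2-yl)benzaldehyde
Product: 17 3-[5-iodo-2,4-bis(methoxymethoxy)phenyl]-7-(methoxymethoxy)-6-(2-methylbut-3-en-2-yl)coumarin, via formylaryl arylacetate ester 16 (not isolated)
Conditions: DCC (1.2 equiv), DMAP (0.2 equiv), CH2Cl2, 0 °C → rt; then DBU (1.5 equiv), rt → 40 °C
Reagents that add atoms: none
Why: Perkin-type 3-arylcoumarin synthesis in its mild carbodiimide form, that is Steglich esterification of the phenol, then DBU-promoted intramolecular Knoevenagel-type aldol addition of the arylacetate enolate to the ortho aldehyde and E1cB dehydration, conditions that spare MOM ethers, aryl iodide and alkene.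

Step 12
Reactants: 11 ortho-alkynylphenol; 17 ring-C iodo coumarin
Product: 18 hexa-MOM 3-aroylbenzofuran [2-[2,4-bis(methoxymethoxy)-5-(2-methylbut-3-en-2-yl)phenyl]-6-(methoxymethoxy)benzofuran-3-yl] [2,4-bis(methoxymethoxy)-5-[7-(methoxymethoxy)-6-(2-methylbut-3-en-2-yl)-2-oxochromen-3-yl]phenyl] ketone
Conditions: Pd(PPh3)4 (5 mol %), dry K2CO3 (4 equiv), CO (balloon, raised to a few bar if needed), MeCN/THF, 45–50 °C, 11 (1.2 equiv) added slowly
Reagents that add atoms: carbon monoxide, [C-]#[O+]
Why: Oxidative addition of iodide 17 to zerovalent palladium and fast CO insertion give an aroylpalladium iodide (divalent palladium) that binds the alkyne of deprotonated 11; the phenoxide oxygen attacks C2 on the face away from the metal, and reductive elimination from the benzofuran-3-yl(aroyl)palladium species makes the C3–C(=O) bond and returns the catalyst. The closest known reaction type is exactly this one, the palladium-catalysed carbonylative annulation of ortho-alkynylphenols with aryl iodides to 3-aroylbenzofurans. The furan ring closes in the 5-endo-dig mode by anti oxypalladation. No stereocentre is created. The step needs CO insertion ahead of alkyne activation and C-acylation instead of O-acylation: the electron-rich ortho-alkoxy arylpalladium migrates onto CO quickly under a CO atmosphere, slow addition of 11 lets the acyl complex form first, and the alkyne sits next to the only free OH of either partner because all six other phenol oxygens are MOM-masked. The two vinyl groups hang on quaternary carbons and are too hindered for Heck-type insertion at this temperature, and dry K2CO3 leaves the coumarin lactone closed.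

Step 13
Reactants: 18 hexa-MOM 3-aroylbenzofuran
Product: 19 hexa-MOM diarylcarbinol (C=O of 18 reduced to CHOH; racemic)
Conditions: NaBH4 (5 equiv), CeCl3·7H2O (1.5 equiv), THF/MeOH, 0 °C → rt; NaHCO3 (aq) quench
Reagents that add atoms: none
Why: Luche-type 1,2-reduction, in which the hard methoxyborohydrides formed in methanol attack the ketone and are poor at conjugate addition to the electron-rich 7-alkoxy-3-arylcoumarin, whose lactone carbonyl NaBH4 does not reduce; the carbinol centre arises as a racemate without control and is erased in step 14.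

Step 14
Reactants: 19 hexa-MOM diarylcarbinol
Product: 20 hexa-MOM ether of the target (CHOH of 19 replaced by CH2)
Conditions: Et3SiH (5 equiv), TFA (2 equiv), CH2Cl2, −40 → 0 °C; NaHCO3 (aq) quench
Reagents that add atoms: none
Why: Ionic deoxygenation (ionic hydrogenation): a little TFA at low temperature ionises the carbinol to a cation stabilised by the benzofuran and the 2,4-dialkoxyphenyl ring, Et3SiH traps it irreversibly, the MOM group on O-2' of ring A blocks pyran closure onto the cation, and aryl MOM ethers, monosubstituted alkenes and the coumarin do not react under these conditions.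

Step 15
Reactants: 20 hexa-MOM ether of the target
Product: 21 target CNP0380243.0: 3-[5-[[2-[2,4-dihydroxy-5-(2-methylbut-3-en-2-yl)phenyl]-6-hydroxybenzofuran-3-yl]methyl]-2,4-dihydroxyphenyl]-7-hydroxy-6-(2-methylbut-3-en-2-yl)chromen-2-one
Conditions: 3 M HCl (aq)/MeOH/THF, 45 °C
Reagents that add atoms: none
Why: Acid-catalysed transacetalisation of the six aryl MOM ethers to methanol; the monosubstituted vinyl groups are protonated far more slowly than the acetals, so addition of the freed ortho phenols to them should not compete at this acidity and temperature.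

Compound list
1 | 5-bromo-2,4-dihydroxybenzaldehyde | O=Cc1cc(Br)c(O)cc1O | starting material
2 | 5-bromo-2,4-bis(methoxymethoxy)benzaldehyde | O=Cc1cc(Br)c(OCOC)cc1OCOC | intermediate
3 | 1-bromo-5-(dimethoxymethyl)-2,4-bis(methoxymethoxy)benzene | COC(OC)c1cc(Br)c(OCOC)cc1OCOC | intermediate
4 | prenylboronic acid pinacol ester | CC(C)=CCB1OC(C)(C)C(C)(C)O1 | starting material
5 | 1-(dimethoxymethyl)-2,4-bis(methoxymethoxy)-5-(2-methylbut-3-en-2-yl)benzene (not isolated) | COC(OC)c1cc(C(C)(C)C=C)c(OCOC)cc1OCOC | intermediate
6 | 2,4-bis(methoxymethoxy)-5-(2-methylbut-3-en-2-yl)benzaldehyde | O=Cc1cc(C(C)(C)C=C)c(OCOC)cc1OCOC | intermediate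
7 | 1-ethynyl-2,4-bis(methoxymethoxy)-5-(2-methylbut-3-en-2-yl)benzene | C#Cc1cc(C(C)(C)C=C)c(OCOC)cc1OCOC | intermediate
8 | 2-hydroxy-4-(methoxymethoxy)-5-(2-methylbut-3-en-2-yl)benzaldehyde | O=Cc1cc(C(C)(C)C=C)c(OCOC)cc1O | intermediate
9 | 4-iodoresorcinol | Oc1ccc(I)c(O)c1 | starting material
10 | 2-iodo-5-(methoxymethoxy)phenol | COCOc1ccc(I)c(O)c1 | intermediate
11 | 2-{[2,4-bis(methoxymethoxy)-5-(2-methylbut-3-en-2-yl)phenyl]ethynyl}-5-(methoxymethoxy)phenol | C=CC(C)(C)c1cc(C#Cc2ccc(OCOC)cc2O)c(OCOC)cc1OCOC | intermediate
12 | methyl 2,4-dihydroxyphenylacetate | COC(=O)Cc1ccc(O)cc1O | starting material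
13 | methyl 2-[2,4-bis(methoxymethoxy)phenyl]acetate | COC(=O)Cc1ccc(OCOC)cc1OCOC | intermediate
14 | methyl 2-[5-iodo-2,4-bis(methoxymethoxy)phenyl]acetate | COC(=O)Cc1cc(I)c(OCOC)cc1OCOC | intermediate
15 | 2-[5-iodo-2,4-bis(methoxymethoxy)phenyl]acetic acid | O=C(O)Cc1cc(I)c(OCOC)cc1OCOC | intermediate
16 | 2-formyl-5-(methoxymethoxy)-4-(2-methylbut-3-en-2-yl)phenyl 2-[5-iodo-2,4-bis(methoxymethoxy)phenyl]acetate (not isolated) | O=Cc1cc(C(C)(C)C=C)c(OCOC)cc1OC(=O)Cc1cc(I)c(OCOC)cc1OCOC | intermediate
17 | 3-[5-iodo-2,4-bis(methoxymethoxy)phenyl]-7-(methoxymethoxy)-6-(2-methylbut-3-en-2-yl)coumarin | C=CC(C)(C)c1cc2cc(-c3cc(I)c(OCOC)cc3OCOC)c(=O)oc2cc1OCOC | intermediate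
18 | hexa-MOM 3-aroylbenzofuran (target with C=O in place of CH2, six MOM ethers) | C=CC(C)(C)c1cc(-c2oc3cc(OCOC)ccc3c2C(=O)c2cc(-c3cc4cc(C(C)(C)C=C)c(OCOC)cc4oc3=O)c(OCOC)cc2OCOC)c(OCOC)cc1OCOC | intermediate
19 | hexa-MOM diarylcarbinol (racemic) | C=CC(C)(C)c1cc(-c2oc3cc(OCOC)ccc3c2C(O)c2cc(-c3cc4cc(C(C)(C)C=C)c(OCOC)cc4oc3=O)c(OCOC)cc2OCOC)c(OCOC)cc1OCOC | intermediate
20 | hexa-MOM ether of the target | C=CC(C)(C)c1cc(-c2oc3cc(OCOC)ccc3c2Cc2cc(-c3cc4cc(C(C)(C)C=C)c(OCOC)cc4oc3=O)c(OCOC)cc2OCOC)c(OCOC)cc1OCOC | intermediate
21 | CNP0380243.0 | C=CC(C)(C)c1cc(-c2oc3cc(O)ccc3c2Cc2cc(-c3cc4cc(C(C)(C)C=C)c(O)cc4oc3=O)c(O)cc2O)c(O)cc1O | target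

Total step count: 15.
Longest linear sequence: 9 steps (1, 2, 3, 4, 7, 12, 13, 14, 15; the branch 1, 2, 3, 5, 11, 12–15 is equally long).

Steps most likely to fail

Step 12. The aroylpalladium species may be intercepted at the phenoxide oxygen (ester formation). The alkyne may be activated before CO has inserted, or the alkynylphenol may simply cycloisomerise.
- The fallback sets out from 11 and 17 and comes back at 18. It separates ring closure from acylation while CO remains the source of the bridging carbon.
- Alkynylphenol 11 is closed by 5-endo-dig iodocyclisation (I2, NaHCO3, MeCN, rt) to 3-iodo-2-[2,4-bis(methoxymethoxy)-5-(2-methylbut-3-en-2-yl)phenyl]-6-(methoxymethoxy)benzofuran F1.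
- Iodide 17 is converted by Miyaura borylation (B2pin2, PdCl2(dppf), KOAc, dioxane, 80 °C) into the ring-C pinacol boronate of the coumarin F2.
- A carbonylative Suzuki–Miyaura coupling of F1 with F2 (PdCl2(PPh3)2, K2CO3, anisole, CO 1 atm, 80 °C) then gives ketone 18.

Step 3. γ-Selectivity may erode through σ–π–σ isomerisation of the allylpalladium intermediate. Reductive elimination at the quaternary carbon next to an ortho OMOM group may also be slow, which leaves time for protodeboronation.
- The fallback sets out from 3 and comes back at 5. It builds the quaternary carbon from an enolate, so no allyl regiochemistry is involved.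
- Palladium-catalysed α-arylation of the lithium enolate of methyl isobutyrate with 3 (LiNCy2, Pd(dba)2, P(t-Bu)3, toluene, rt) gives methyl 2-[5-(dimethoxymethyl)-2,4-bis(methoxymethoxy)phenyl]-2-methylpropanoate F3.
- DIBAL-H (toluene, −78 °C) gives 2-[5-(dimethoxymethyl)-2,4-bis(methoxymethoxy)phenyl]-2-methylpropanal F4.
- Wittig methylenation (Ph3PCH3Br, KOt-Bu, THF, 0 °C) gives acetal 5, which is hydrolysed as in step 3 to 6.

Step 13. Hydride delivery to a hindered ketone flanked by two donor rings may be slow. Conjugate reduction or opening of the coumarin could then catch up.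
- The fallback sets out from 18 and comes back at 19. It masks the lactone as a carboxylate during the reduction.
- NaOH (aq, THF/MeOH, 50 °C) opens the coumarin to the disodium (Z)-coumarinate of the ketone F5, in which carboxylate and phenoxide shut down both the acyl and the conjugate position.
- NaBH4 in the same alkaline medium can then be heated (50–60 °C) until the ketone is consumed, giving the disodium (Z)-coumarinate of the carbinol F6.
- Buffering with AcOH to about pH 5 at 0 °C lets the (Z)-ortho-hydroxycinnamic acid relactonise spontaneously to 19.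

Further compounds
F1 | step 12 | 3-iodo-2-[2,4-bis(methoxymethoxy)-5-(2-methylbut-3-en-2-yl)phenyl]-6-(methoxymethoxy)benzofuran | C=CC(C)(C)c1cc(-c2oc3cc(OCOC)ccc3c2I)c(OCOC)cc1OCOC
F2 | step 12 | 3-[2,4-bis(methoxymethoxy)-5-(4,4,5,5-tetramethyl-1,3,2-dioxaborolan-2-yl)phenyl]-7-(methoxymethoxy)-6-(2-methylbut-3-en-2-yl)coumarin | C=CC(C)(C)c1cc2cc(-c3cc(B4OC(C)(C)C(C)(C)O4)c(OCOC)cc3OCOC)c(=O)oc2cc1OCOC
F3 | step 3 | methyl 2-[5-(dimethoxymethyl)-2,4-bis(methoxymethoxy)phenyl]-2-methylpropanoate | COC(=O)C(C)(C)c1cc(C(OC)OC)c(OCOC)cc1OCOC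
F4 | step 3 | 2-[5-(dimethoxymethyl)-2,4-bis(methoxymethoxy)phenyl]-2-methylpropanal | O=CC(C)(C)c1cc(C(OC)OC)c(OCOC)cc1OCOC
F5 | step 13 | disodium (Z)-coumarinate of ketone 18 (lactone opened) | [Na+].[Na+].[O-]C(=O)/C(c1cc(C(=O)c2c(-c3cc(C(C)(C)C=C)c(OCOC)cc3OCOC)oc3cc(OCOC)ccc23)c(OCOC)cc1OCOC)=C\c1cc(C(C)(C)C=C)c(OCOC)cc1[O-]
F6 | step 13 | disodium (Z)-coumarinate of carbinol 19 (lactone opened, racemic carbinol) | [Na+].[Na+].[O-]C(=O)/C(c1cc(C(O)c2c(-c3cc(C(C)(C)C=C)c(OCOC)cc3OCOC)oc3cc(OCOC)ccc23)c(OCOC)cc1OCOC)=C\c1cc(C(C)(C)C=C)c(OCOC)cc1[O-]
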